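Remark on the chemistry: here the ring is numbered C1 (quaternary, OMe and the C7 carboxyl), C2H2, C3, C4, C5 (acylated oxygen), C6H2, which makes the target (1S,3R,4R,5R). "Top face" means the face of O3 and O4, "bottom face" the face of O5. 2-Deoxy-L-ribose is taken as a commercially available sugar.

## Structural features

The target is a single cyclohexane ring, C1–C6, in which C1 is quaternary and carries a methoxy group and the C7 carboxyl, C2 and C6 are methylenes, and C3, C4 and C5 are three contiguous carbinol carbons; O5 alone is esterified with an (E)-3,4-dihydroxycinnamoyl (caffeoyl) chain. O3 and O4 are cis on the top face, O5 is trans to O4 on the bottom face, and at C1 the methoxy group is on the top face and the carboxyl on the bottom face, cis to O5, so that C1 is a stereocentre only through its 1,3-relationships to C3 and C5. The fragile groups are the catechol (oxidation, base), the enoate and the secondary ester, which migrates to a free neighbouring hydroxyl above neutral pH, and the cis O5/carboxyl pair can close a bicyclic lactone whenever O5 is free and C7 is at the acid level. The real difficulty is not the skeleton but the tertiary methyl ether at a quaternary stereocentre with no adjacent stereocentre, together with the acylation of O5 alone among three secondary hydroxyls. The key step exploits the C5–C6 bond, which joins a carbinol carbon to a methylene on the quaternary carbon: C5 becomes an aldehyde and C6 the γ-terminus of a 2-substituted allylsilane whose central carbon is C1 and whose silylmethyl carbon is C7. Ring closure then leaves an exocyclic C1=C7 alkene and O5 as the only free hydroxyl, homoallylic to that alkene, which is what the later oxygenation of C1 and C7 needs. Read from C1 to C5, the cis C3/C4 diol is the 3,4-diol of 2-deoxy-L-erythro-pentose, so C1–C5 and both stereocentres can be bought in one sugar and carried as a cis-fused acetonide. The open-chain aldehyde 7 is (2R,3R) and the ring-closed alcohol 8 is (3R,4S,5R), which is the spatial arrangement of C3 (R) and C4 (R) in 16 (the letter at C4 changes only through substituent priorities), so neither structure needs a stereochemical correction.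

## Logic of the disconnections

16 ⇒ 15. The two aryl O–acetyl bonds and the two C–O bonds of the isopropylidene acetal are cut last. The acetal keeps O3 and O4 blocked until the final step, so the caffeoyl group has nowhere to migrate. The forward step must be acidic and must spare the alkyl enoate and the tertiary methyl ether.

15 ⇒ 13 (through 14). The carboxyl is traced to the C7 carbinol. Because O5 is already acylated at this point, oxidation cannot close the O5/C7 lactone and the acid needs no protecting group. The oxidant has to act on a neopentyl-type carbinol and tolerate the enoate and the aryl acetates.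

13 ⇒ 12. The C1–OMe bond is cut to a C1/C7 spiro-epoxide. The tertiary ether then arises by invertive solvolysis and not by alkylation of a tertiary alcohol, and one epoxide supplies both the C1 oxygen and the C7 oxygen. The forward step must attack C1 from the side opposite to the epoxide oxygen under acid mild enough for the acetal and the acetates.

12 ⇒ 9 + 11, and 11 ⇒ 10. The O5–acyl bond is cut at the stage where O5 is the only hydroxyl in the molecule and has just finished its directing role. The phenols of 10 are masked as acetates so that the acid can be activated. Activation must be neutral and free of chloride because of the epoxide.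

9 ⇒ 8. Both C–O bonds of the epoxide are cut to the exocyclic alkene. The homoallylic O5–H must deliver oxygen to its own face, which is also the face remote from the acetal. This requires O5 to be trans to O4 already in 8, so a wrong C5 epimer has to be corrected before this step and not by a late inverting esterification with the acyl fragment.

8 ⇒ 7 (key disconnection). The C5–C6 bond is cut, opening the ring to an aldehyde and a 2-substituted allylsilane. One C–C bond, the ring and the C5 stereocentre are formed together, and the alkene needed for C1 and C7 appears as a consequence of the mechanism. The forward step needs a monodentate Lewis acid and facial control from C4.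

7 ⇒ 6. The aldehyde is traced to the primary alcohol. The oxidation must not epimerise the α-oxygenated C4 and must leave the allylsilane intact.

6 ⇒ 3 + two molecules of 4 (through 5). The C1–C6 and C1–C7 bonds are cut back to a lactone carbonyl and two silylmethyl nucleophiles, one of which keeps its silicon and one of which loses it in the elimination. Ring opening of the lactone releases the C5 carbinol, so no protecting group is needed at either end. An alkylative assembly from a four-carbon lactone-derived fragment is not used, because it places a sulfonate γ to an acyl oxygen (which recloses the lactone by O-alkylation) and exposes that acyl group to an alkenylmagnesium reagent. The forward step needs a non-basic organometallic, because the C3 oxygen is β to the carbonyl.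

3 ⇒ 2 ⇒ 1. The lactone is traced to the lactol and then the acetal C–O bonds are cut. All of C1–C5 and both stereocentres come from 1. The acetal must form on the cis 3,4-diol of the pyranose form.

## Other disconnections considered

Alternative 1: Ireland–Claisen ring contraction.
- Cut and key step: the cut is C1–C2, with the C4 oxygen reconnected to the carboxyl carbon, so the carbocycle is traced to the vinyl δ-lactone A1. A1 would be enolised, O-silylated and warmed; the ring-bound ketene acetal can only rearrange through a boat, forming C1–C2, breaking C4–O and giving the cyclohexene acid A2.
- In its favour: the methyl ether is already on the lactone α-carbon, so quaternary C1 with OMe and carboxyl would be created in one stereospecific pericyclic event, and C7 needs no later oxidation. On both points this is better than the chosen plan, which spends steps 6, 9 and 10 on C1 and C7. The mechanism is also cleaner (concerted, neutral, no Lewis acid near an acetal).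
- Against it here: A1 needs its silyloxy group trans to the vinyl group for the carboxyl to end up cis to O5, and no cheap chiral-pool compound supplies those two stereocentres. O3 and O4 would still have to be added to A2 by cis-dihydroxylation anti to the O5 silyl ether, a facial question of about the same weight as step 6 (equal), followed by acetal formation, desilylation and acylation.
- Comparison: on structure, the chosen plan buys C3 and C4 and sets C5 and C1 by substrate control, whereas this alternative makes C1 more elegantly but has to construct C3–C5. On mechanism the sigmatropic step is the more predictable of the two ring closures. On step economy the alternative is estimated two to three steps longer.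

Alternative 2: aldol closure of a citrate-type core.
- Cut and key step: the cut is C4–C5, opening the ring to the keto aldehyde A3, which already carries OMe and the ester at C1. A chiral secondary amine would form the enamine on the C4 side of the C3 ketone and add it to the C5 aldehyde (6-enolendo) to give the β-hydroxy ketone A4.
- In its favour: two adjacent stereocentres and the ring in one metal-free step, and the C1 substitution and carboxyl oxidation level are in place from the start (better than the chosen plan on that point). O5 would emerge as the only free hydroxyl, which is equal to the situation in 9.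
- Against it here: A3 is chiral only through the difference between two remote arms, so it requires desymmetrisation of a prochiral quaternary carbon, for which no dependable method can be named. The methoxy group is β to both carbonyls of A3 and to the ketone of A4, so E1cB loss of methanol threatens under amine catalysis. Catalyst control of C4/C5 must also match the fixed C1 across a 1,3-relationship, and the C3 ketone must then be reduced cis to O4.
- Comparison: on structure, A4 is closer to the target at C1 and C7 than 8 is. On mechanism, it rests on catalyst control and an unsolved asymmetric start, where the chosen plan rests on a chiral-pool diol and a well-precedented cationic cyclisation. On step economy, the sequence after A4 might be short, but the preparation of enantiopure A3 is open-ended.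

Alternative 3: Diels–Alder reaction of a chiral α-oxyacrylate equivalent.
- Cut and key step: the cuts are C1–C6 and C2–C3. The dienophile A5 and buta-1,3-diene A6 would combine in a thermal [4+2] addition on the face opposite to tert-butyl to give the spiro adduct A7.
- In its favour: two C–C bonds and the ring from very simple materials in one step, which is better bond economy than step 5. C1 is set by the acetal centre and the carboxyl is present from the start.
- Against it here: A7 has no oxygen on C3–C5. These would have to be relayed from the carboxyl (halolactonisation onto C5, elimination to a C3=C4 alkene, cis-dihydroxylation, lactone opening), after which O5 is tied to the carboxyl and both must be separated again. The C1 oxygen emerges as the tertiary hydroxyl of an α-hydroxy acid, and its O-methylation is exactly what step 9 of the chosen plan avoids. A6 is a gas that needs pressure, and facial control rests on a remote substituent.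
- Comparison: on structure and mechanism the ring construction is stronger (concerted, two bonds), while the oxygenation and the methyl ether are weaker than in the chosen plan. On step economy the route is estimated three to four steps longer.

Key step: step 5

## Route

Step 1
Reactants: 1 2-deoxy-L-ribose
Product: 2 2-deoxy-3,4-O-isopropylidene-L-erythro-pentopyranose (anomeric mixture)
Conditions: 2-methoxypropene, PPTS (cat.), EtOAc, 0 °C → rt
Reagents that add atoms: 2-methoxypropene, COC(C)=C
Why: Acid-catalysed acetal exchange with the enol ether selects the cis-vicinal 3,4-diol of the pyranose form, the only pair that gives an unstrained cis-fused dioxolane, and leaves the anomeric hydroxyl free; this is the known acetonide protection of 2-deoxyribose and touches no stereocentre.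

Step 2
Reactants: 2 2-deoxy-3,4-O-isopropylidene-L-erythro-pentopyranose
Product: 3 2-deoxy-3,4-O-isopropylidene-L-erythro-pentono-1,5-lactone
Conditions: TEMPO (cat.), PhI(OAc)2, CH2Cl2, rt
Reagents that add atoms: none
Why: Oxoammonium oxidation of a lactol to the lactone; the non-basic medium avoids β-elimination of the C3 oxygen.

Step 3
Reactants: 3 2-deoxy-3,4-O-isopropylidene-L-erythro-pentono-1,5-lactone; 4 (trimethylsilyl)methylmagnesium chloride
Product: 6 (2S,3R)-2,3-(isopropylidenedioxy)-5-[(trimethylsilyl)methyl]hex-5-en-1-ol, via bis(silylmethyl)carbinol 5 (not isolated)
Conditions: 4 (4 equiv., two of which are incorporated), CeCl3 (anhydrous, 4 equiv.), THF, −78 °C → rt; aq. NH4Cl; then SiO2, CH2Cl2, rt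
Reagents that add atoms: second equivalent of (trimethylsilyl)methylmagnesium chloride 4, C[Si](C)(C)C[Mg]Cl
Why: Two molecules of 4 are incorporated: the weakly basic reagent formed from Me3SiCH2MgCl and CeCl3 adds twice to the lactone carbonyl without enolisation or β-elimination, and the bis(β-silyl) tertiary carbinol 5 then undergoes Peterson elimination on silica, losing one silyl group as trimethylsilanol, to give the 2-substituted allylsilane. Ring opening frees the C5 carbinol, so C6 and C7 are attached and the future aldehyde carbon is unmasked in one operation; this is the known allylsilane synthesis from esters and lactones, and it touches neither stereocentre.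

Step 4
Reactants: 6 (2S,3R)-2,3-(isopropylidenedioxy)-5-[(trimethylsilyl)methyl]hex-5-en-1-ol
Product: 7 (2R,3R)-2,3-(isopropylidenedioxy)-5-[(trimethylsilyl)methyl]hex-5-enal
Conditions: Dess–Martin periodinane, NaHCO3, CH2Cl2, 0 °C → rt; used at once
Reagents that add atoms: none
Why: Dess–Martin oxidation under buffered, amine-free conditions should give the α-alkoxy aldehyde without epimerising the cis-substituted dioxolane carbon C4 and leaves the allylsilane untouched.

Step 5
Reactants: 7 (2R,3R)-2,3-(isopropylidenedioxy)-5-[(trimethylsilyl)methyl]hex-5-enal
Product: 8 (3R,4S,5R)-3,4-(isopropylidenedioxy)-1-methylenecyclohexan-5-ol (target numbering; O5 trans to O4)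
Conditions: BF3·OEt2 (1.5 equiv.), CH2Cl2, −78 °C; aq. NaHCO3 quench at −78 °C
Reagents that add atoms: none
Why: BF3 binds the aldehyde oxygen, the γ-carbon C6 of the allylsilane adds to C5, the positive charge developing at C1 is stabilised by the C7–Si bond, and loss of silicon to fluoride leaves the exocyclic C1=C7 alkene; this is an intramolecular Hosomi–Sakurai reaction, the known way from 2-(ω-oxoalkyl)allylsilanes to 3-methylenecyclohexanols. The cyclohexane closes 6-exo-trig at the carbonyl, with the allylsilane π bond inside the forming ring, through a chair in which the cis-fused dioxolane takes one axial and one equatorial position. The only new stereocentre, C5, is controlled by C4 and, through the ring fusion, by C3. In chair A (O4 equatorial, O3 axial) the BF3-bound oxygen should go equatorial, because the axial position is 1,3-diaxial to O3, and the C4–O4 bond is then antiperiplanar to the forming C5–C6 bond; this gives O5 trans to O4. In chair B (O4 axial, O3 equatorial) an axial carbonyl oxygen, with its dipole opposed to C4–O4, also gives the trans alcohol, whereas the equatorial one, which leads to the cis alcohol, has the two C–O dipoles nearly eclipsed and becomes favourable only if the Lewis acid chelates O5 and O4. The step therefore needs a monodentate Lewis acid, and SnCl4, TiCl4 or MgBr2 are to be avoided. Low temperature, short contact and a cold basic quench guard against protodesilylation, acetal cleavage and epimerisation at C4.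

Step 6
Reactants: 8 (3R,4S,5R)-3,4-(isopropylidenedioxy)-1-methylenecyclohexan-5-ol
Product: 9 6,7-(isopropylidenedioxy)-1-oxaspiro[2.5]octan-5-ol (the C1/C7 spiro-epoxide of 8, epoxide oxygen on the bottom face, cis to O5)
Conditions: VO(acac)2 (5 mol %), tBuOOH (1.5 equiv., in decane), CH2Cl2, 0 °C → rt
Reagents that add atoms: tert-butyl hydroperoxide, CC(C)(C)OO
Why: Hydroxyl-directed epoxidation: the vanadium-bound O5 alkoxide delivers the peroxide oxygen to the homoallylic exocyclic alkene on its own face (chair with O5 axial), which is also the face remote from the acetal. This places the C1–O bond on the bottom face and C7 on the top face.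

Step 7
Reactants: 10 caffeic acid
Product: 11 3,4-di-O-acetylcaffeic acid
Conditions: Ac2O, pyridine, DMAP (cat.), rt; then 1 M HCl, H2O
Reagents that add atoms: acetic anhydride, CC(=O)OC(C)=O
Why: Acetylation of both phenols; any mixed anhydride at the carboxyl is hydrolysed in the aqueous work-up. Acetates are expected to survive steps 8–10 and to leave under the acid of step 11.

Step 8
Reactants: 9 6,7-(isopropylidenedioxy)-1-oxaspiro[2.5]octan-5-ol; 11 3,4-di-O-acetylcaffeic acid
Product: 12 5-O-(3,4-di-O-acetylcaffeoyl) ester of 9
Conditions: DCC, DMAP (cat.), CH2Cl2, 0 °C → rt
Reagents that add atoms: none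
Why: Steglich esterification of the only hydroxyl in the molecule; the neutral, chloride-free activation spares the spiro-epoxide, and C5 is not a reacting centre, so its configuration is retained.

Step 9
Reactants: 12 5-O-(3,4-di-O-acetylcaffeoyl) ester of 9
Product: 13 1-(hydroxymethyl)-3,4-(isopropylidenedioxy)-1-methoxycyclohex-5-yl (E)-3-(3,4-diacetoxyphenyl)prop-2-enoate (OMe on the top face, CH2OH on the bottom face, cis to O5)
Conditions: MeOH/CH2Cl2 (1:1), CSA (10 mol %), 0 °C; Et3N quench
Reagents that add atoms: methanol, CO
Why: Acid-catalysed solvolysis of a 2,2-disubstituted epoxide: methanol attacks the protonated epoxide at the tertiary carbon C1 from the side opposite to the leaving oxygen (borderline SN2, inversion), which puts OMe on the top face and the C7 carbinol on the face of O5. The O5 ester carbonyl lies on the same face as the leaving oxygen and cannot participate from the rear, and the oxygens at C3, C5 and C7 disfavour a free cation that would erode the inversion.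

Step 10
Reactants: 13 1-(hydroxymethyl)-3,4-(isopropylidenedioxy)-1-methoxycyclohex-5-yl (E)-3-(3,4-diacetoxyphenyl)prop-2-enoate
Product: 15 3,4-O-isopropylidene derivative of the target with both phenols masked as acetates, via C7 aldehyde 14 (not isolated)
Conditions: TEMPO (20 mol %), PhI(OAc)2 (2.5 equiv.), MeCN/H2O (1:1), rt
Reagents that add atoms: water, O
Why: Oxoammonium oxidation of the only free hydroxyl to aldehyde 14, whose hydrate is oxidised on to the acid. C1 is quaternary, so nothing can epimerise, and the mildly acidic medium tolerates the enoate, the aryl acetates and the acetal.

Step 11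
Reactants: 15 3,4-O-isopropylidene derivative of the target with both phenols masked as acetates
Product: 16 target
Conditions: 1 M aq. HCl/THF (1:1), rt
Reagents that add atoms: none
Why: Aqueous acid hydrolyses the acetal and both aryl acetates in one operation. The acidic medium prevents migration of the caffeoyl group to O4 and autoxidation of the catechol, the alkyl enoate and the tertiary methyl ether are stable to it, and lactonisation is excluded because O5 is acylated and O3 and O4 are trans to the carboxyl.

## Compound list

1 | 2-deoxy-L-ribose (2-deoxy-L-erythro-pentose, drawn as open-chain (3R,4S)-3,4,5-trihydroxypentanal) | O=CC[C@@H](O)[C@@H](O)CO | starting material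
2 | 2-deoxy-3,4-O-isopropylidene-L-erythro-pentopyranose (cis-fused acetonide, anomeric mixture) | OC1C[C@H]2OC(C)(C)O[C@H]2CO1 | intermediate
3 | 2-deoxy-3,4-O-isopropylidene-L-erythro-pentono-1,5-lactone ((3R,4S), cis-fused) | O=C1C[C@H]2OC(C)(C)O[C@H]2CO1 | intermediate
4 | (trimethylsilyl)methylmagnesium chloride | C[Si](C)(C)C[Mg]Cl | starting material
5 | (2S,3R)-2,3-(isopropylidenedioxy)-6-(trimethylsilyl)-5-[(trimethylsilyl)methyl]hexane-1,5-diol | OC[C@@H]1OC(C)(C)O[C@@H]1CC(O)(C[Si](C)(C)C)C[Si](C)(C)C | intermediate (not isolated)
6 | (2S,3R)-2,3-(isopropylidenedioxy)-5-[(trimethylsilyl)methyl]hex-5-en-1-ol | OC[C@@H]1OC(C)(C)O[C@@H]1CC(=C)C[Si](C)(C)C | intermediate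
7 | (2R,3R)-2,3-(isopropylidenedioxy)-5-[(trimethylsilyl)methyl]hex-5-enal | O=C[C@@H]1OC(C)(C)O[C@@H]1CC(=C)C[Si](C)(C)C | intermediate
8 | (3R,4S,5R)-3,4-(isopropylidenedioxy)-1-methylenecyclohexan-5-ol (target numbering; O3/O4 cis, O5 trans to O4) | C=C1C[C@H]2OC(C)(C)O[C@H]2[C@H](O)C1 | intermediate
9 | 6,7-(isopropylidenedioxy)-1-oxaspiro[2.5]octan-5-ol (C1/C7 spiro-epoxide of 8; epoxide oxygen cis to O5, trans to O3/O4) | C3[C@@]1(O3)C[C@H]2OC(C)(C)O[C@H]2[C@H](O)C1 | intermediate
10 | caffeic acid, (E)-3-(3,4-dihydroxyphenyl)prop-2-enoic acid | OC(=O)/C=C/c1ccc(O)c(O)c1 | starting material
11 | 3,4-di-O-acetylcaffeic acid, (E)-3-(3,4-diacetoxyphenyl)prop-2-enoic acid | CC(=O)Oc1ccc(/C=C/C(=O)O)cc1OC(C)=O | intermediate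
12 | 5-O-(3,4-di-O-acetylcaffeoyl) ester of 9 (acyloxy group and epoxide oxygen cis) | C3[C@@]1(O3)C[C@H]2OC(C)(C)O[C@H]2[C@H](OC(=O)/C=C/c4ccc(OC(C)=O)c(OC(C)=O)c4)C1 | intermediate
13 | 1-(hydroxymethyl)-3,4-(isopropylidenedioxy)-1-methoxycyclohex-5-yl (E)-3-(3,4-diacetoxyphenyl)prop-2-enoate (OMe cis to O3/O4, CH2OH cis to O5) | CO[C@@]1(CO)C[C@H]2OC(C)(C)O[C@H]2[C@H](OC(=O)/C=C/c4ccc(OC(C)=O)c(OC(C)=O)c4)C1 | intermediate
14 | 1-formyl-3,4-(isopropylidenedioxy)-1-methoxycyclohex-5-yl (E)-3-(3,4-diacetoxyphenyl)prop-2-enoate (same configuration as 13) | CO[C@@]1(C=O)C[C@H]2OC(C)(C)O[C@H]2[C@H](OC(=O)/C=C/c4ccc(OC(C)=O)c(OC(C)=O)c4)C1 | intermediate (not isolated)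
15 | 3,4-O-isopropylidene derivative of the target with both phenols masked as acetates (numbering used here) | CO[C@@]1(C(=O)O)C[C@H]2OC(C)(C)O[C@H]2[C@H](OC(=O)/C=C/c4ccc(OC(C)=O)c(OC(C)=O)c4)C1 | intermediate
16 | (1S,3R,4R,5R)-5-{[(E)-3-(3,4-dihydroxyphenyl)prop-2-enoyl]oxy}-3,4-dihydroxy-1-methoxycyclohexane-1-carboxylic acid | CO[C@@]1(C(=O)O)C[C@@H](O)[C@@H](O)[C@H](OC(=O)/C=C/c2ccc(O)c(O)c2)C1 | target

## Step count and least certain steps

Total step count: 11 (step 7 prepares the acyl fragment). Longest linear sequence: 10 steps (1–6 and 8–11, from 1 to 16).

Step 5 (key step). The most likely failure is insufficient facial control at the aldehyde, giving the C5 epimer. The two cis-leading chairs are penalised only by a 1,3-diaxial contact and by dipole alignment, and both effects weaken if the chair flattens under the cis-fused dioxolane. Protodesilylation by adventitious acid is the second risk. Fallback, from 7 back to 8: the closure would be run under deliberate chelation control (SnCl4 or MgBr2·OEt2, CH2Cl2, −78 °C), where chair B with an equatorial, chelated carbonyl oxygen should dominate, to give the all-cis alcohol (3R,4S,5S)-3,4-(isopropylidenedioxy)-1-methylenecyclohexan-5-ol F1. Mitsunobu esterification (4-nitrobenzoic acid, PPh3, DIAD, PhMe, 0 °C → rt) should then invert C5 by attack from the face remote from the acetal to give the 4-nitrobenzoate of 8 F2, and K2CO3/MeOH would release 8.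

Step 6. The most likely failure is incomplete facial selectivity, because direction by a homoallylic hydroxyl is weaker than by an allylic one, together with opening of the acid-sensitive spiro-epoxide by the Lewis-acidic metal. Fallback, from 8 back to 9: oxygen would be delivered through a tether. Boc2O/DMAP gives the O5 tert-butyl carbonate of 8 F3. IBr in PhMe/CH2Cl2 at −80 °C closes the cyclic carbonate bridging O5 and the C1 oxygen with iodomethyl at C1 on the top face F4; the tether can only form the C1–O bond on the face of O5. K2CO3 in MeOH then cleaves the carbonate, and the C1 alkoxide displaces iodide at C7 to give 9.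

Step 9. The most likely failures are erosion of the invertive course through partial cation character at C1, a competing hydride shift to a C1 aldehyde, or an opening so slow that the acid begins to solvolyse the aryl acetates and the acetal. The epoxide is deactivated by three nearby oxygens and rear-side approach is syn to O3. Fallback, from 9 back to 13: the epoxide would be opened in 9 itself (MeOH, CSA cat., 0 °C), where the free cis O5–H activates the epoxide by internal hydrogen bonding and no acetate is present, to give 1-(hydroxymethyl)-3,4-(isopropylidenedioxy)-1-methoxycyclohexan-5-ol F5. Selective silylation of the primary hydroxyl (TBSCl, imidazole, CH2Cl2) would give the C7 tert-butyldimethylsilyl ether of that diol F6, Steglich esterification with 11 (DCC, DMAP) its 5-O-(3,4-di-O-acetylcaffeoyl) ester F7, and HF·pyridine in THF would remove the silyl group to give 13.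

Step 10. The most likely failure is stalling of the oxidation at the hindered neopentyl-type carbinol or at aldehyde 14, because the oxoammonium salt is bulky, with slow side reactions of the hypervalent iodine reagent on long exposure. Fallback, from 13 back to 15: the oxidation would be split into two stages with unhindered oxidants of a different kind, Dess–Martin periodinane (NaHCO3, CH2Cl2) to isolate 14, then NaClO2, NaH2PO4 and 2-methylbut-2-ene in tBuOH/H2O to give 15. No new compound is involved.

## Further compounds

F1 | step 5 | (3R,4S,5S)-3,4-(isopropylidenedioxy)-1-methylenecyclohexan-5-ol (C5 epimer of 8, O5 cis to O4) | C=C1C[C@H]2OC(C)(C)O[C@H]2[C@@H](O)C1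
F2 | step 5 | 4-nitrobenzoate of 8 (O5 trans to O4) | C=C1C[C@H]2OC(C)(C)O[C@H]2[C@H](OC(=O)c3ccc(cc3)[N+](=O)[O-])C1
F3 | step 6 | O5 tert-butyl carbonate of 8 | C=C1C[C@H]2OC(C)(C)O[C@H]2[C@H](OC(=O)OC(C)(C)C)C1
F4 | step 6 | cyclic carbonate bridging O5 and the C1 oxygen, iodomethyl at C1 on the top face | IC[C@@]13C[C@H]2OC(C)(C)O[C@H]2[C@H](OC(=O)O3)C1
F5 | step 9 | 1-(hydroxymethyl)-3,4-(isopropylidenedioxy)-1-methoxycyclohexan-5-ol (OMe cis to O3/O4, CH2OH cis to O5) | CO[C@@]1(CO)C[C@H]2OC(C)(C)O[C@H]2[C@H](O)C1
F6 | step 9 | C7 tert-butyldimethylsilyl ether of F5 | CO[C@@]1(CO[Si](C)(C)C(C)(C)C)C[C@H]2OC(C)(C)O[C@H]2[C@H](O)C1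
F7 | step 9 | 5-O-(3,4-di-O-acetylcaffeoyl) ester of F6 | CO[C@@]1(CO[Si](C)(C)C(C)(C)C)C[C@H]2OC(C)(C)O[C@H]2[C@H](OC(=O)/C=C/c4ccc(OC(C)=O)c(OC(C)=O)c4)C1
F0 | step 10 | none | none
A1 | alternative 1 | 5-(tert-butyldimethylsilyloxy)-3-methoxy-6-vinyltetrahydropyran-2-one, silyloxy trans to vinyl (C3 configuration is lost on enolisation) | C=C[C@@H]1OC(=O)C(OC)C[C@H]1O[Si](C)(C)C(C)(C)C
A2 | alternative 1 | 5-(tert-butyldimethylsilyloxy)-1-methoxycyclohex-3-ene-1-carboxylic acid (carboxyl cis to the silyloxy group) | CO[C@@]1(C(=O)O)CC=C[C@H](O[Si](C)(C)C(C)(C)C)C1
A3 | alternative 2 | tert-butyl 2-methoxy-5-(4-methoxybenzyloxy)-4-oxo-2-(2-oxoethyl)pentanoate | CO[C@@](CC=O)(C(=O)OC(C)(C)C)CC(=O)COCc1ccc(OC)cc1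
A4 | alternative 2 | tert-butyl 5-hydroxy-1-methoxy-4-(4-methoxybenzyloxy)-3-oxocyclohexane-1-carboxylate | CO[C@@]1(C(=O)OC(C)(C)C)CC(=O)[C@@H](OCc2ccc(OC)cc2)[C@H](O)C1
A5 | alternative 3 | (R)-2-tert-butyl-5-methylene-1,3-dioxolan-4-one | C=C1O[C@@H](C(C)(C)C)OC1=O
A6 | alternative 3 | buta-1,3-diene | C=CC=C
A7 | alternative 3 | 2-tert-butyl-1,3-dioxaspiro[4.5]dec-7-en-4-one (diastereomer from addition anti to tert-butyl) | O=C1O[C@H](C(C)(C)C)O[C@]12CCC=CC2
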